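**Retrosynthetic overview**
- Target ⇒ 6-iodo oxepine-fused flavone + (E)-alkenyl pinacol boronate (Suzuki–Miyaura, last step), after 4'-O-debenzylation.
- Oxepine ⇒ aryl C2'–O bond by intramolecular SNAr of an (R)-secondary alkoxide on a 2'-fluoride; the carbinol ⇒ CBS reduction of an α'-hydroxy ketone.
- Key C–C bond (C3–CH2) ⇒ central carbon of the ring A/ring B β-diketone + CH2 of 3-hydroxy-3-methylbutan-2-one. Both are carbonyl α-carbons (natural nucleophiles), so the methyl ketone is used with reversed polarity as its α-bromo derivative (enolonium equivalent), on the lithium polyanion in the aroylation flask.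
- β-Diketone ⇒ 2',6'-dihydroxy-4'-methoxyacetophenone + 4-(benzyloxy)-2-fluorobenzoyl chloride; the C6 handle ⇒ 5-OH-directed iodination.
- Ring order: rings A and B are bought; ring C (pyranone) closes in the key flask; the oxepine closes second.

Assumption: the four building blocks named above, including the (E)-alkenyl pinacol boronate, are taken as catalogue compounds; the stereocentre of the target reads as (R) from the SMILES.

**Step 1**
Reactants: 1 3-hydroxy-3-methylbutan-2-one
Product: 2 1-bromo-3-hydroxy-3-methylbutan-2-one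
Conditions: Br2 (1.0 equiv), MeOH, 0 °C → rt; H2O work-up
Reagents that add atoms: bromine, BrBr
Why: Acid-catalysed α-bromination of a ketone through its enol; only the methyl side of 1 can enolise and methanol limits over-bromination, so the nucleophilic α-carbon becomes an electrophilic (enolonium-equivalent) CH2Br.

**Step 2**
Reactants: 3 1-(2,6-dihydroxy-4-methoxyphenyl)ethan-1-one; 4 4-(benzyloxy)-2-fluorobenzoic acid; 2 1-bromo-3-hydroxy-3-methylbutan-2-one
Product: 8 2-[4-(benzyloxy)-2-fluorophenyl]-5-hydroxy-3-(3-hydroxy-3-methyl-2-oxobutyl)-7-methoxy-4H-chromen-4-one, via acid chloride 5 (not isolated), via β-diketone 6 (not isolated), via triketone 7 (not isolated)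
Conditions: 4, (COCl)2, DMF (cat.), CH2Cl2, rt, evaporate; 3, LiN(SiMe3)2 (4.1 equiv), THF, −78 → −10 °C, then 5, −78 °C → rt; then 2 (1.3 equiv), DMPU, 0 → 40 °C; then 3 M HCl/MeOH, 60 °C
Reagents that add atoms: none
Why: Proposed new method: the lithium trianion of 3 is C-aroylated by 5 (Cushman polyanion variant of the Baker–Venkataraman/Claisen acylation, any O-aroylated material rearranging under the same base), the resulting lithium β-diketonate 6 is alkylated at its central carbon by the α-bromoketone 2 acting as the enolonium (a2) equivalent of 3-hydroxy-3-methylbutan-2-one (SN2 at the primary CH2Br is favoured because the ketone carbonyl next to the quaternary carbinol is hindered, which disfavours Feist–Benary attack), and acid then closes ring C by cyclodehydration of 7 with a flanking phenol; the closest known reactions are α-haloketone C-alkylation of β-diketonates and the alkylation/cyclodehydration route to 3-alkylflavones, and no stereocentre is formed.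

**Step 3**
Reactants: 8 2-[4-(benzyloxy)-2-fluorophenyl]-5-hydroxy-3-(3-hydroxy-3-methyl-2-oxobutyl)-7-methoxy-4H-chromen-4-one
Product: 9 2-[4-(benzyloxy)-2-fluorophenyl]-5-hydroxy-3-(3-hydroxy-3-methyl-2-oxobutyl)-6-iodo-7-methoxy-4H-chromen-4-one
Conditions: BnMe3N+ ICl2− (1.05 equiv), CaCO3, CH2Cl2/MeOH (5:2), rt
Reagents that add atoms: benzyltrimethylammonium dichloroiodate, C[N+](C)(C)Cc1ccccc1.Cl[I-]Cl
Why: Electrophilic aromatic iodination with a dichloroiodate salt, which in 5-hydroxy-7-alkoxyflavones goes ortho to the free chelated 5-OH (C6), while ring B (fluoro, mono-alkoxy, attached to the electron-poor pyranone) and the buffered ketone stay untouched.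

**Step 4**
Reactants: 9 2-[4-(benzyloxy)-2-fluorophenyl]-5-hydroxy-3-(3-hydroxy-3-methyl-2-oxobutyl)-6-iodo-7-methoxy-4H-chromen-4-one
Product: 10 2-[4-(benzyloxy)-2-fluorophenyl]-3-[(2R)-2,3-dihydroxy-3-methylbutyl]-5-hydroxy-6-iodo-7-methoxy-4H-chromen-4-one
Conditions: (S)-2-methyl-CBS-oxazaborolidine (0.3 equiv), catecholborane (3 equiv), toluene/CH2Cl2, −78 → −40 °C; then MeOH, aq. NaHCO3
Reagents that add atoms: none
Why: Corey–Bakshi–Shibata reduction: the (S)-oxazaborolidine places the bulky C(CH3)2O–boron substituent in the large-group position and the CH2–flavonyl arm in the small one, so hydride is delivered to the face that gives the (R)-carbinol, while the chelated vinylogous-ester C4 carbonyl and the aryl iodide do not react with catecholborane at low temperature.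

**Step 5**
Reactants: 10 2-[4-(benzyloxy)-2-fluorophenyl]-3-[(2R)-2,3-dihydroxy-3-methylbutyl]-5-hydroxy-6-iodo-7-methoxy-4H-chromen-4-one
Product: 11 (R)-oxepine-fused flavone: 5-hydroxy-6-iodo-7-methoxyflavone with C3 and O-2' bridged by CH2–CH[C(CH3)2OH] and 4'-O-benzyl
Conditions: KN(SiMe3)2 (3.3 equiv), THF/DMPU (4:1), 0 → 65 °C; then aq. HCl to pH 5
Reagents that add atoms: none
Why: Intramolecular nucleophilic aromatic substitution (addition–elimination): the secondary potassium alkoxide attacks the 2'-fluoride, whose Meisenheimer intermediate is stabilised through C2 into the pyranone carbonyl, closing the 7-membered ring in preference to the 8-membered ring from the tertiary alkoxide, and since no bond to the stereocentre is broken the (R) configuration is retained.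

**Step 6**
Reactants: 11 (R)-oxepine-fused flavone with 6-iodo and 4'-O-benzyl
Product: 12 (R)-oxepine-fused flavone: 5-hydroxy-6-iodo-7-methoxyflavone with C3 and O-2' bridged by CH2–CH[C(CH3)2OH] and free 4'-OH
Conditions: BCl3 (4 equiv), pentamethylbenzene (3 equiv), CH2Cl2, −78 °C, 30 min; then MeOH
Reagents that add atoms: none
Why: Lewis-acid debenzylation with a cation scavenger (Friedel–Crafts transfer of the benzyl cation to pentamethylbenzene) cleaves the benzyl aryl ether at −78 °C, where the non-chelated 7-OMe, the secondary alkyl aryl ether of the oxepine, the tertiary alcohol and the aryl iodide are left intact.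

**Step 7**
Reactants: 12 (R)-oxepine-fused flavone with 6-iodo and free 4'-OH; 13 2-[(E)-3-methylbut-1-en-1-yl]-4,4,5,5-tetramethyl-1,3,2-dioxaborolane
Product: 14 CNP0216454.1: (R)-oxepine-fused flavone with 5-OH; 6-[(E)-3-methylbut-1-enyl]; 7-OMe; 4'-OH
Conditions: Pd(PPh3)4 (5 mol%), K2CO3 (3 equiv), 1,4-dioxane/H2O (4:1), 85 °C
Reagents that add atoms: none
Why: Suzuki–Miyaura coupling of the aryl iodide with the (E)-alkenyl boronate proceeds with retention of alkene geometry and tolerates the free phenols and the tertiary alcohol, the remote stereocentre being untouched.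

**Compound list**
1 | 3-hydroxy-3-methylbutan-2-one | CC(=O)C(C)(C)O | starting material
2 | 1-bromo-3-hydroxy-3-methylbutan-2-one | CC(C)(O)C(=O)CBr | intermediate
3 | 1-(2,6-dihydroxy-4-methoxyphenyl)ethan-1-one (2',6'-dihydroxy-4'-methoxyacetophenone) | CC(=O)c1c(O)cc(OC)cc1O | starting material
4 | 4-(benzyloxy)-2-fluorobenzoic acid | OC(=O)c1ccc(OCc2ccccc2)cc1F | starting material
5 | 4-(benzyloxy)-2-fluorobenzoyl chloride (not isolated) | O=C(Cl)c1ccc(OCc2ccccc2)cc1F | intermediate
6 | 1-[4-(benzyloxy)-2-fluorophenyl]-3-(2,6-dihydroxy-4-methoxyphenyl)propane-1,3-dione (not isolated) | COc1cc(O)c(C(=O)CC(=O)c2ccc(OCc3ccccc3)cc2F)c(O)c1 | intermediate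
7 | 1-[4-(benzyloxy)-2-fluorophenyl]-3-(2,6-dihydroxy-4-methoxyphenyl)-2-(3-hydroxy-3-methyl-2-oxobutyl)propane-1,3-dione (not isolated) | COc1cc(O)c(C(=O)C(CC(=O)C(C)(C)O)C(=O)c2ccc(OCc3ccccc3)cc2F)c(O)c1 | intermediate
8 | 2-[4-(benzyloxy)-2-fluorophenyl]-5-hydroxy-3-(3-hydroxy-3-methyl-2-oxobutyl)-7-methoxy-4H-chromen-4-one | COc1cc(O)c2c(=O)c(CC(=O)C(C)(C)O)c(-c3ccc(OCc4ccccc4)cc3F)oc2c1 | intermediate
9 | 2-[4-(benzyloxy)-2-fluorophenyl]-5-hydroxy-3-(3-hydroxy-3-methyl-2-oxobutyl)-6-iodo-7-methoxy-4H-chromen-4-one | COc1cc2oc(-c3ccc(OCc4ccccc4)cc3F)c(CC(=O)C(C)(C)O)c(=O)c2c(O)c1I | intermediate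
10 | 2-[4-(benzyloxy)-2-fluorophenyl]-3-[(2R)-2,3-dihydroxy-3-methylbutyl]-5-hydroxy-6-iodo-7-methoxy-4H-chromen-4-one | COc1cc2oc(-c3ccc(OCc4ccccc4)cc3F)c(C[C@H](C(C)(C)O)O)c(=O)c2c(O)c1I | intermediate
11 | (R)-oxepine-fused flavone: 5-hydroxy-6-iodo-7-methoxyflavone with C3 and O-2' bridged by CH2–CH[C(CH3)2OH]; 4'-O-benzyl | COc1cc2oc3c(c(=O)c2c(O)c1I)C[C@H](C(C)(C)O)Oc1cc(OCc2ccccc2)ccc1-3 | intermediate
12 | (R)-oxepine-fused flavone as 11 but with free 4'-OH | COc1cc2oc3c(c(=O)c2c(O)c1I)C[C@H](C(C)(C)O)Oc1cc(O)ccc1-3 | intermediate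
13 | 2-[(E)-3-methylbut-1-en-1-yl]-4,4,5,5-tetramethyl-1,3,2-dioxaborolane | CC(C)/C=C/B1OC(C)(C)C(C)(C)O1 | starting material
14 | CNP0216454.1: (R)-oxepine-fused flavone with 5-OH; 6-[(E)-3-methylbut-1-enyl]; 7-OMe; 4'-OH | COc1cc2oc3c(c(=O)c2c(O)c1/C=C/C(C)C)C[C@H](C(C)(C)O)Oc1cc(O)ccc1-3 | target

**Totals**
Total step count: 7. Longest linear sequence: 7 steps (1 → 2 → 8 → 9 → 10 → 11 → 12 → 14).

**Steps most likely to fail**

Step 2 (one-flask aroylation, reversed-polarity alkylation and cyclodehydration). The lithium polyanion may alkylate sluggishly or on oxygen, and furan formation can compete with pyranone closure. The fallback sets out from 3 and 5 and comes back at 8. 3 is O-aroylated with one equivalent of 5 (K2CO3, acetone) to the mono-ester 2-acetyl-3-hydroxy-5-methoxyphenyl 4-(benzyloxy)-2-fluorobenzoate F1. Baker–Venkataraman O-to-C acyl migration (KOH, pyridine, 50 °C) gives 6, which is now isolated. Isolated 6 is alkylated as its soft potassium enolate with 2 (K2CO3, acetone, rt) to 7, and 7 is cyclodehydrated (HCl, MeOH) to 8. The same bond is made with the same enolonium equivalent, but through an intramolecular acyl transfer and a separate soft-enolate alkylation instead of an intermolecular polyanion cascade.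

Step 5 (SNAr closure of the oxepine). The 2'-fluoride is only activated through the vinylogous carbonyl, and the 5-phenoxide lowers that activation further. The fallback sets out from 3 and 2 and comes back at 11; it replaces addition–elimination by metal-catalysed C–O coupling on a bromide. 4-(Benzyloxy)-2-bromobenzoic acid F2 is converted to 4-(benzyloxy)-2-bromobenzoyl chloride F3 and taken with 3 and 2 through the chemistry of step 2, by way of the bromo β-diketone F4 and the bromo triketone F5, to the 2'-bromo flavone ketone F6. CBS reduction as in step 4 gives the 2'-bromo (R)-diol F7. Pd-catalysed intramolecular etherification (Pd(OAc)2, t-BuXPhos, Cs2CO3, toluene, 80 °C) closes the ring with retention to the 6-unsubstituted oxepine F8. Iodination as in step 3 then gives 11.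

Step 4 (CBS reduction next to free OH groups). Alkoxyborane formation at the tertiary alcohol could open a non-selective intramolecular hydride delivery and erode the ee. The fallback sets out from 9 and comes back at 10; it replaces asymmetric catalysis by resolution. NaBH4 (MeOH/THF, −40 °C) reduces the side-chain ketone to racemic 2-[4-(benzyloxy)-2-fluorophenyl]-3-(2,3-dihydroxy-3-methylbutyl)-5-hydroxy-6-iodo-7-methoxy-4H-chromen-4-one F9. The (R) enantiomer 10 is then separated by preparative chromatography on a chiral stationary phase (supercritical CO2/MeOH).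

**Further compounds**
F1 | step 2 | 2-acetyl-3-hydroxy-5-methoxyphenyl 4-(benzyloxy)-2-fluorobenzoate | CC(=O)c1c(O)cc(OC)cc1OC(=O)c1ccc(OCc2ccccc2)cc1F
F2 | step 5 | 4-(benzyloxy)-2-bromobenzoic acid | OC(=O)c1ccc(OCc2ccccc2)cc1Br
F3 | step 5 | 4-(benzyloxy)-2-bromobenzoyl chloride | O=C(Cl)c1ccc(OCc2ccccc2)cc1Br
F4 | step 5 | 1-[4-(benzyloxy)-2-bromophenyl]-3-(2,6-dihydroxy-4-methoxyphenyl)propane-1,3-dione | COc1cc(O)c(C(=O)CC(=O)c2ccc(OCc3ccccc3)cc2Br)c(O)c1
F5 | step 5 | 1-[4-(benzyloxy)-2-bromophenyl]-3-(2,6-dihydroxy-4-methoxyphenyl)-2-(3-hydroxy-3-methyl-2-oxobutyl)propane-1,3-dione | COc1cc(O)c(C(=O)C(CC(=O)C(C)(C)O)C(=O)c2ccc(OCc3ccccc3)cc2Br)c(O)c1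
F6 | step 5 | 2-[4-(benzyloxy)-2-bromophenyl]-5-hydroxy-3-(3-hydroxy-3-methyl-2-oxobutyl)-7-methoxy-4H-chromen-4-one | COc1cc(O)c2c(=O)c(CC(=O)C(C)(C)O)c(-c3ccc(OCc4ccccc4)cc3Br)oc2c1
F7 | step 5 | 2-[4-(benzyloxy)-2-bromophenyl]-3-[(2R)-2,3-dihydroxy-3-methylbutyl]-5-hydroxy-7-methoxy-4H-chromen-4-one | COc1cc(O)c2c(=O)c(C[C@H](C(C)(C)O)O)c(-c3ccc(OCc4ccccc4)cc3Br)oc2c1
F8 | step 5 | (R)-oxepine-fused flavone as 11 but with H in place of the 6-iodo group | COc1cc2oc3c(c(=O)c2c(O)c1)C[C@H](C(C)(C)O)Oc1cc(OCc2ccccc2)ccc1-3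
F9 | step 4 | racemic 2-[4-(benzyloxy)-2-fluorophenyl]-3-(2,3-dihydroxy-3-methylbutyl)-5-hydroxy-6-iodo-7-methoxy-4H-chromen-4-one | COc1cc2oc(-c3ccc(OCc4ccccc4)cc3F)c(CC(O)C(C)(C)O)c(=O)c2c(O)c1I
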